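**Retrosynthetic overview**
1. Target ⇒ 2,3,5-tribromo-6-propyl-4H-pyran-4-one. The side-chain CBr2 is installed last, by double radical C–H bromination next to C6.
2. Pyranone ring ⇒ open-chain 1,4-dibromooct-1-yne-3,5-dione. The key disconnection is O1–C2: the enol oxygen adds to the bromine-bearing alkyne carbon (6-endo-dig) and Br+ is trapped at C3.
3. That ynedione is made in the same flask from 1-(trimethylsilyl)oct-1-yne-3,5-dione (C4–H → C4–Br, C–Si → C–Br).
4. Silyl ynedione ⇒ C4–C5 acylation of the enolate of 4-(trimethylsilyl)but-3-yn-2-one by butanoyl chloride.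
5. Ring order: there is one ring only, the pyranone, closed in the second of three steps.

Assumption: the target SMILES holds no stereocentre (the side-chain carbon carries two bromines). The compound is therefore achiral and no enantiocontrol is needed.

**Step 1**
Reactants: 1 4-(trimethylsilyl)but-3-yn-2-one; 2 butanoyl chloride
Product: 4 1-(trimethylsilyl)oct-1-yne-3,5-dione, via lithium enolate 3 (not isolated)
Conditions: 1 (2.0 equiv), LiN(SiMe3)2 (2.05 equiv), toluene–THF, −78 °C, 30 min; then 2 (1.0 equiv), −78 → −30 °C; cold 1 M HCl quench (surplus 1 recovered)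
Reagents that add atoms: LiN(SiMe3)2 (lithium bis(trimethylsilyl)amide), [Li+].C[Si](C)(C)[N-][Si](C)(C)C (supplies only the Li of 3; none of its atoms remain in 4)
Why: Claisen-type C-acylation of a kinetic lithium enolate by an acid chloride in a weakly polar medium favours C- over O-acylation, the surplus enolate absorbs the acidic proton of the new 1,3-diketone, the SiMe3 cap blocks Michael addition to the ynone, and no stereocentre is formed.

**Step 2**
Reactants: 4 1-(trimethylsilyl)oct-1-yne-3,5-dione
Product: 7 2,3,5-tribromo-6-propyl-4H-pyran-4-one, via C4-bromo silyl ynedione 5 (not isolated), via 1,4-dibromo ynedione 6 (not isolated)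
Conditions: NBS (1.0 equiv), dry acetone, 0 °C, 15 min; then AgNO3 (20 mol %), NBS (2.15 equiv), 4 Å MS, dark, 0 °C → rt; water wash, short silica plug
Reagents that add atoms: N-bromosuccinimide (NBS), O=C1CCC(=O)N1Br
Why: Proposed new method: silver-catalysed brominative 6-endo-dig oxacyclisation of a 1-bromoalkynyl 1,3-diketone. NBS first brominates the enolic C4 (5) and AgNO3/NBS exchanges C–Si for C–Br (6). Monovalent silver then π-activates the bromoynone, so the C5 enol oxygen attacks the carbonyl-polarised, bromine-bearing β-carbon C1 and forms the O1–C2 bond. The adduct cannot lose bromide, because that would need a six-membered cycloalkyne, so the alkynyl bromine stays as C2–Br. The C3 vinyl-silver species is bromodemetalated by the third NBS, which returns Ag+. Any C4 gem-dibromide formed is only a reversible Br+ reservoir. The closest known reaction types are iodine- or iodine monochloride-induced cyclisation of heteroatom-substituted alkynones to 3-iodochromones, acid- or gold-catalysed 6-endo closure of alkynyl 1,3-diketones, and AgNO3/NBS bromodesilylation. None of these has been shown on a haloalkyne terminus to give a 2,3-dihalo-4-pyranone. No stereocentre remains in 7.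

**Step 3**
Reactants: 7 2,3,5-tribromo-6-propyl-4H-pyran-4-one
Product: 9 2,3,5-tribromo-6-(1,1-dibromopropyl)-4H-pyran-4-one, via racemic monobromide 8 (not isolated)
Conditions: NBS (2.4 equiv), PhCF3, 405 nm LED, 45 °C
Reagents that add atoms: N-bromosuccinimide (NBS), O=C1CCC(=O)N1Br
Why: In this Wohl–Ziegler radical bromination Br• abstracts the weakest C–H (next to C6, radical delocalised over C5 and the C4 carbonyl oxygen), all ring positions are already blocked, and the low stationary bromine level from NBS steers the second bromination of 8 to the same bromine-stabilised carbon, which erases the stereocentre of 8 and gives the achiral CBr2 group.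

**Compound list**
1 | 4-(trimethylsilyl)but-3-yn-2-one | CC(=O)C#C[Si](C)(C)C | starting material
2 | butanoyl chloride | CCCC(=O)Cl | starting material
3 | lithium 4-(trimethylsilyl)but-1-en-3-yn-2-olate | [Li+].[O-]C(=C)C#C[Si](C)(C)C | intermediate
4 | 1-(trimethylsilyl)oct-1-yne-3,5-dione (keto–enol mixture, drawn as diketone) | CCCC(=O)CC(=O)C#C[Si](C)(C)C | intermediate
5 | 4-bromo-1-(trimethylsilyl)oct-1-yne-3,5-dione (racemic, enolisable C4) | CCCC(=O)C(Br)C(=O)C#C[Si](C)(C)C | intermediate
6 | 1,4-dibromooct-1-yne-3,5-dione (racemic, enolisable C4) | CCCC(=O)C(Br)C(=O)C#CBr | intermediate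
7 | 2,3,5-tribromo-6-propyl-4H-pyran-4-one | CCCc1oc(Br)c(Br)c(=O)c1Br | intermediate
8 | 2,3,5-tribromo-6-(1-bromopropyl)-4H-pyran-4-one (racemic) | CCC(Br)c1oc(Br)c(Br)c(=O)c1Br | intermediate
9 | 2,3,5-tribromo-6-(1,1-dibromopropyl)-4H-pyran-4-one (achiral) | CCC(Br)(Br)c1oc(Br)c(Br)c(=O)c1Br | target

Total step count: 3. Longest linear sequence: 3.

**Steps most likely to fail**

(a) Step 2, the proposed new ring closure.
- Risks are 5-exo closure to a dibromomethylene furanone, hydrolysis of the vinylogous acyl bromide at C2, and stalling at a C4 gem-dibromide.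
- The fallback uses known chemistry only. It sets out from 4 and comes back at 7.
- Bu4NF/AcOH in THF at 0 °C removes the silyl group to give oct-1-yne-3,5-dione F1.
- Catalytic CF3SO3H in CH2Cl2 closes F1 by the established 6-endo-dig enol addition to 2-propyl-4H-pyran-4-one F2.
- NBS (2.2 equiv, MeCN) brominates both enol-ether β-positions to give 3,5-dibromo-2-propyl-4H-pyran-4-one F3.
- Directed metalation of the remaining ring C–H by (2,2,6,6-tetramethylpiperidin-1-yl)MgCl·LiCl in THF at −78 °C gives chloro(3,5-dibromo-4-oxo-6-propyl-4H-pyran-2-yl)magnesium F4.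
- Quenching F4 by BrCl2C–CCl2Br delivers 7.

(b) Step 3.
- Risks are HBr loss from 8 or 9 to a bromopropenyl side chain, vicinal instead of geminal dibromination, and a slow second abstraction beside the C5 bromine.
- The fallback drops late C–H bromination and brings the CBr2 group in on the acyl partner. It sets out from 2 and 3 and comes back at 9.
- Double Hell–Volhard–Zelinsky-type α-bromination of 2 (NBS 2.3 equiv, cat. HBr, SOCl2, 85 °C) gives 2,2-dibromobutanoyl chloride F5.
- Enolate 3 is trapped by Me3SiCl as trimethyl{[4-(trimethylsilyl)but-1-en-3-yn-2-yl]oxy}silane F6.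
- ZnCl2-assisted acylation of F6 by the activated acid chloride F5 gives 6,6-dibromo-1-(trimethylsilyl)oct-1-yne-3,5-dione F7. The neutral silyl enol ether avoids halophilic attack on the CBr2 group.
- The conditions of step 2 then carry F7 through 4,6,6-tribromo-1-(trimethylsilyl)oct-1-yne-3,5-dione F8 and 1,4,6,6-tetrabromooct-1-yne-3,5-dione F9 directly to 9.

(c) Step 1.
- Risks are O-acylation, double acylation, and premature cyclisation of 4 on work-up.
- The fallback replaces acylation by aldol addition plus oxidation. It sets out from 3 and comes back at 4.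
- Addition of 3 to butanal (CCCC=O) in THF at −78 °C, followed by an AcOH quench, gives racemic 5-hydroxy-1-(trimethylsilyl)oct-1-yn-3-one F10.
- Dess–Martin periodinane (CH2Cl2, NaHCO3, 0 °C) oxidises F10 to 4.

**Further compounds**
F1 | step 2 | oct-1-yne-3,5-dione | CCCC(=O)CC(=O)C#C
F2 | step 2 | 2-propyl-4H-pyran-4-one | CCCc1cc(=O)cco1
F3 | step 2 | 3,5-dibromo-2-propyl-4H-pyran-4-one | CCCc1occ(Br)c(=O)c1Br
F4 | step 2 | chloro(3,5-dibromo-4-oxo-6-propyl-4H-pyran-2-yl)magnesium | CCCc1oc([Mg]Cl)c(Br)c(=O)c1Br
F5 | step 3 | 2,2-dibromobutanoyl chloride | CCC(Br)(Br)C(=O)Cl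
F6 | step 3 | trimethyl{[4-(trimethylsilyl)but-1-en-3-yn-2-yl]oxy}silane | C=C(O[Si](C)(C)C)C#C[Si](C)(C)C
F7 | step 3 | 6,6-dibromo-1-(trimethylsilyl)oct-1-yne-3,5-dione | CCC(Br)(Br)C(=O)CC(=O)C#C[Si](C)(C)C
F8 | step 3 | 4,6,6-tribromo-1-(trimethylsilyl)oct-1-yne-3,5-dione (racemic) | CCC(Br)(Br)C(=O)C(Br)C(=O)C#C[Si](C)(C)C
F9 | step 3 | 1,4,6,6-tetrabromooct-1-yne-3,5-dione (racemic) | CCC(Br)(Br)C(=O)C(Br)C(=O)C#CBr
F10 | step 1 | 5-hydroxy-1-(trimethylsilyl)oct-1-yn-3-one (racemic) | CCCC(O)CC(=O)C#C[Si](C)(C)C
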